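**Plan**

Numbering (cyclodeca[b]furan): O1, C2 (lactone C=O), C3 (CH2OH), C3a, C4 (methacrylate), C5, C6 (Me), C7, C8 (OAc), C9 (CH2), C10 (OH, Me), C11, C11a.
Retrosynthesis: (i) the 11E-ylidene butenolide goes back to a 2,3,4-trisubstituted furan (singlet-oxygen oxidation, then dehydration); (ii) the ten-membered ring is cut at C9–C10, an aldol bond between the enolate of a C8 ketone and a C10 methyl ketone; (iii) the open chain is cut at C8–C9 (chloromethyl unit), C6–CH3 (carbocupration of an ynamide), C4–C5 (propargylation of a furan aldehyde) and C11–C11a (allylation of the furan, allyl = masked acetonyl).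
Enabling feature: O8 and O10 are 1,3-related across the C9 methylene, so C8(=O)–C9–C10(OH) is an aldol retron, and the ring to be closed is pre-bent by two rigid cis units, the furan edge C3a–C11a and the 6Z alkene.
Forward order: the furan ring is present from the start and receives both side chains (steps 1–9); the ten-membered carbocycle is closed in step 10; the furan is turned into the ylidene butenolide in steps 15–16.
Stereochemistry: C4 from a catalyst-controlled propargylation; C10 from the ring-closing aldol under control of C4; C8 from a hydroxyl-directed 1,3-syn reduction; 6Z from syn-carbocupration; 11E enforced by the ring.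

Key step: step 10

Assumption: the (R)-configured phosphoric acid of step 4 is taken to deliver the propargyl group to the Re face of aldehyde 5 (R carbinol); if the sense is the opposite, its enantiomer is used.

**Route**

Step 1
Reactants: 1 furan-3,4-diyldimethanol
Product: 2 {4-[(tert-butyldiphenylsilyloxy)methyl]furan-3-yl}methanol
Conditions: NaH (1.0 equiv), THF, 0 °C; TBDPSCl (1.0 equiv), 0 °C → rt
Reagents that add atoms: tert-butyl(chloro)diphenylsilane, CC(C)(C)[Si](Cl)(c1ccccc1)c1ccccc1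
Why: Monosilylation of a symmetrical diol through its monosodium alkoxide (O-silylation) differentiates the two hydroxymethyl groups; no stereocenter is involved.

Step 2
Reactants: 2 {4-[(tert-butyldiphenylsilyloxy)methyl]furan-3-yl}methanol
Product: 4 {2-allyl-4-[(tert-butyldiphenylsilyloxy)methyl]furan-3-yl}methanol, via dilithiated furylmethanol 3 (not isolated)
Conditions: n-BuLi (2.2 equiv), THF, −78 → 0 °C; allyl bromide, −78 °C → rt; aq. NH4Cl
Reagents that add atoms: allyl bromide, C=CCBr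
Why: Alkoxide-directed ortho-lithiation places lithium at C2 of the furan next to the CH2OLi group (five-membered chelate), and the furyllithium is C-alkylated by allyl bromide, the allyl group serving as a masked acetonyl unit.

Step 3
Reactants: 4 {2-allyl-4-[(tert-butyldiphenylsilyloxy)methyl]furan-3-yl}methanol
Product: 5 2-allyl-4-[(tert-butyldiphenylsilyloxy)methyl]furan-3-carbaldehyde
Conditions: activated MnO2 (excess), CH2Cl2, rt
Reagents that add atoms: none
Why: MnO2 oxidation of a furylmethanol (benzylic-type alcohol) to the aldehyde leaves the allyl group and the silyl ether untouched.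

Step 4
Reactants: 5 2-allyl-4-[(tert-butyldiphenylsilyloxy)methyl]furan-3-carbaldehyde
Product: 6 (1R)-1-{2-allyl-4-[(tert-butyldiphenylsilyloxy)methyl]furan-3-yl}but-3-yn-1-ol
Conditions: allenylboronic acid pinacol ester (1.5 equiv), (R)-3,3′-bis(2,4,6-triisopropylphenyl)-1,1′-binaphthyl-2,2′-diyl hydrogen phosphate (5 mol %), 4 Å MS, toluene, −20 → 0 °C; aqueous work-up
Reagents that add atoms: allenylboronic acid pinacol ester, C=C=CB1OC(C)(C)C(C)(C)O1
Why: Chiral phosphoric acid-catalysed propargylboration passes through a closed six-membered SE2′ transition state organised by the catalyst, which should set the R carbinol (future C4) by Re-face attack.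

Step 5
Reactants: 6 (1R)-1-{2-allyl-4-[(tert-butyldiphenylsilyloxy)methyl]furan-3-yl}but-3-yn-1-ol
Product: 7 (R)-2-allyl-4-[(tert-butyldiphenylsilyloxy)methyl]-3-[1-(triethylsilyloxy)but-3-yn-1-yl]furan
Conditions: Et3SiCl, imidazole, 4-(dimethylamino)pyridine (cat.), CH2Cl2, 0 °C → rt
Reagents that add atoms: chlorotriethylsilane, CC[Si](Cl)(CC)CC
Why: Silyl ether protection of the secondary alcohol makes the following organolithium and cuprate steps possible and keeps the later C8 ketone from forming a hemiketal.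

Step 6
Reactants: 7 (R)-2-allyl-4-[(tert-butyldiphenylsilyloxy)methyl]-3-[1-(triethylsilyloxy)but-3-yn-1-yl]furan
Product: 8 (5R)-5-{2-allyl-4-[(tert-butyldiphenylsilyloxy)methyl]furan-3-yl}-N-methoxy-N-methyl-5-(triethylsilyloxy)pent-2-ynamide
Conditions: n-BuLi (1.05 equiv), THF, −78 °C; ClC(O)N(OMe)Me, −78 → 0 °C
Reagents that add atoms: N-methoxy-N-methylcarbamoyl chloride, CON(C)C(Cl)=O
Why: Deprotonation of the terminal alkyne and acylation of the lithium acetylide with the carbamoyl chloride gives the alkynyl Weinreb amide (acetylide acylation).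

Step 7
Reactants: 8 (5R)-5-{2-allyl-4-[(tert-butyldiphenylsilyloxy)methyl]furan-3-yl}-N-methoxy-N-methyl-5-(triethylsilyloxy)pent-2-ynamide
Product: 9 (2Z,5R)-5-{2-allyl-4-[(tert-butyldiphenylsilyloxy)methyl]furan-3-yl}-N-methoxy-N,3-dimethyl-5-(triethylsilyloxy)pent-2-enamide
Conditions: Me2CuLi (from CuI and 2 MeLi), THF, −78 °C; MeOH then aq. NH4Cl at −78 °C
Reagents that add atoms: lithium dimethylcuprate, [Li+].C[Cu-]C
Why: Conjugate addition of the Gilman cuprate to the ynamide is a syn-carbocupration, so low-temperature protonation of the vinylcopper species leaves the C4 methylene and the amide carbonyl cis and sets the Z trisubstituted alkene (future C6=C7).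

Step 8
Reactants: 9 (2Z,5R)-5-{2-allyl-4-[(tert-butyldiphenylsilyloxy)methyl]furan-3-yl}-N-methoxy-N,3-dimethyl-5-(triethylsilyloxy)pent-2-enamide
Product: 10 (3Z,6R)-6-{2-allyl-4-[(tert-butyldiphenylsilyloxy)methyl]furan-3-yl}-1-chloro-4-methyl-6-(triethylsilyloxy)hex-3-en-2-one
Conditions: ICH2Cl, MeLi·LiBr, THF/Et2O, −78 °C; aq. NH4Cl
Reagents that add atoms: chloroiodomethane, ClCI
Why: Chloromethyllithium formed in situ by iodine–lithium exchange adds once to the Weinreb amide, whose chelated tetrahedral adduct collapses only on work-up (Weinreb ketone synthesis with a carbenoid), giving the α′-chloro enone without conjugate addition or loss of the Z geometry.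

Step 9
Reactants: 10 (3Z,6R)-6-{2-allyl-4-[(tert-butyldiphenylsilyloxy)methyl]furan-3-yl}-1-chloro-4-methyl-6-(triethylsilyloxy)hex-3-en-2-one
Product: 11 (3Z,6R)-6-{4-[(tert-butyldiphenylsilyloxy)methyl]-2-(2-oxopropyl)furan-3-yl}-1-chloro-4-methyl-6-(triethylsilyloxy)hex-3-en-2-one
Conditions: PdCl2 (10 mol %), Cu(OAc)2 (20 mol %), O2 (1 atm), DMA/H2O, rt
Reagents that add atoms: water, O
Why: Tsuji–Wacker oxidation converts the only terminal monosubstituted alkene into the methyl ketone by Markovnikov hydroxypalladation, the acetate-buffered copper co-catalyst keeping the medium mild for the silyl ethers and the chloro ketone.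

Step 10
Reactants: 11 (3Z,6R)-6-{4-[(tert-butyldiphenylsilyloxy)methyl]-2-(2-oxopropyl)furan-3-yl}-1-chloro-4-methyl-6-(triethylsilyloxy)hex-3-en-2-one
Product: 13 (4R,6Z,10R)-3-[(tert-butyldiphenylsilyloxy)methyl]-10-hydroxy-6,10-dimethyl-4-(triethylsilyloxy)-4,5,10,11-tetrahydrocyclodeca[b]furan-8(9H)-one, via samarium dienolate 12 (not isolated)
Conditions: SmI2 (2.2 equiv), THF, −78 °C, slow addition of 11 to about 2 mM; pH 7 buffer at −78 °C
Reagents that add atoms: none
Why: Two-electron reduction of the C–Cl bond by samarium diiodide gives the cross-conjugated trivalent samarium dienolate 12 regiospecifically at C9, and this enolate adds to the C10 methyl ketone through a samarium-bridged chair-like transition state (intramolecular samarium Reformatsky-type aldol, the closest precedent being SmI2-mediated ketol closures of medium rings). The ten-membered carbocycle closes in a 10-(enolendo)-exo-trig mode, helped by the furan edge C3a–C11a and the 6Z alkene, which leave only C4, C5 and C11 as freely rotating ring atoms. The new C10 stereocenter is controlled by C4: allylic strain with the C3 side chain holds C4–H in the furan plane, the bulky OSiEt3 group then shields one face, the chain folds over the other, and the chelate with the ketone methyl group pointing out of the ring should deliver the 10R ketol. The step needs chemoselectivity (C–Cl reduction ahead of ketone or enone reduction, secured by the much faster reduction of α-halo ketones at −78 °C), regioselectivity (enolate only at C9 and not at the more acidic C11, secured by the position of chlorine) and cyclization over intermolecular reaction (secured by slow addition at high dilution). The Z geometry of C6=C7 is untouched because the dienolate is cross-conjugated.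

Step 11
Reactants: 13 (4R,6Z,10R)-3-[(tert-butyldiphenylsilyloxy)methyl]-10-hydroxy-6,10-dimethyl-4-(triethylsilyloxy)-4,5,10,11-tetrahydrocyclodeca[b]furan-8(9H)-one
Product: 14 (4R,6Z,8R,10S)-3-[(tert-butyldiphenylsilyloxy)methyl]-6,10-dimethyl-4-(triethylsilyloxy)-4,5,8,9,10,11-hexahydrocyclodeca[b]furan-8,10-diol
Conditions: Et2BOMe (1.2 equiv), THF/MeOH, −78 °C; NaBH4, −78 °C; AcOH, then co-evaporation with MeOH
Reagents that add atoms: none
Why: Narasaka–Prasad reduction: Et2BOMe ties the C10 hydroxyl and the C8 ketone into a six-membered boron chelate and external hydride attacks the face leading to the chair-like dioxaborinane, which should give the 8R alcohol 1,3-syn to O10 (the C10 descriptor changes from R to S only because the CIP ranking of its neighbours changes).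

Step 12
Reactants: 14 (4R,6Z,8R,10S)-3-[(tert-butyldiphenylsilyloxy)methyl]-6,10-dimethyl-4-(triethylsilyloxy)-4,5,8,9,10,11-hexahydrocyclodeca[b]furan-8,10-diol
Product: 15 (4R,6Z,8R,10S)-3-[(tert-butyldiphenylsilyloxy)methyl]-10-hydroxy-6,10-dimethyl-4-(triethylsilyloxy)-4,5,8,9,10,11-hexahydrocyclodeca[b]furan-8-yl acetate
Conditions: Ac2O, pyridine, 4-(dimethylamino)pyridine (cat.), CH2Cl2, 0 °C
Reagents that add atoms: acetic anhydride, CC(=O)OC(C)=O
Why: Selective esterification: the secondary allylic C8 alcohol is acetylated while the tertiary C10 alcohol reacts far more slowly.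

Step 13
Reactants: 15 (4R,6Z,8R,10S)-3-[(tert-butyldiphenylsilyloxy)methyl]-10-hydroxy-6,10-dimethyl-4-(triethylsilyloxy)-4,5,8,9,10,11-hexahydrocyclodeca[b]furan-8-yl acetate
Product: 16 (4R,6Z,8R,10S)-3-[(tert-butyldiphenylsilyloxy)methyl]-4,10-dihydroxy-6,10-dimethyl-4,5,8,9,10,11-hexahydrocyclodeca[b]furan-8-yl acetate
Conditions: HF·pyridine, pyridine, THF, 0 °C
Reagents that add atoms: none
Why: Buffered fluoride desilylation removes the secondary triethylsilyl ether much faster than the primary tert-butyldiphenylsilyl ether and does not disturb the acetate.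

Step 14
Reactants: 16 (4R,6Z,8R,10S)-3-[(tert-butyldiphenylsilyloxy)methyl]-4,10-dihydroxy-6,10-dimethyl-4,5,8,9,10,11-hexahydrocyclodeca[b]furan-8-yl acetate
Product: 17 (4R,6Z,8R,10S)-8-acetoxy-3-[(tert-butyldiphenylsilyloxy)methyl]-10-hydroxy-6,10-dimethyl-4,5,8,9,10,11-hexahydrocyclodeca[b]furan-4-yl 2-methylprop-2-enoate
Conditions: methacrylic anhydride, Et3N, 4-(dimethylamino)pyridine (cat.), CH2Cl2, 0 °C → rt
Reagents that add atoms: methacrylic anhydride, C=C(C)C(=O)OC(=O)C(C)=C
Why: Nucleophile-catalysed acyl transfer esterifies the only reactive hydroxyl, the secondary C4 alcohol, with retention of configuration.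

Step 15
Reactants: 17 (4R,6Z,8R,10S)-8-acetoxy-3-[(tert-butyldiphenylsilyloxy)methyl]-10-hydroxy-6,10-dimethyl-4,5,8,9,10,11-hexahydrocyclodeca[b]furan-4-yl 2-methylprop-2-enoate
Product: 19 (4R,6Z,8R,10S)-8-acetoxy-3-[(tert-butyldiphenylsilyloxy)methyl]-10,11a-dihydroxy-6,10-dimethyl-2-oxo-2,4,5,8,9,10,11,11a-octahydrocyclodeca[b]furan-4-yl 2-methylprop-2-enoate (C11a configuration open), via furan endoperoxide 18 (not isolated)
Conditions: O2, visible light, 5,10,15,20-tetraphenylporphyrin (cat.), i-Pr2NEt, CH2Cl2, −78 °C → rt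
Reagents that add atoms: dioxygen, O=O
Why: Singlet oxygen adds to the electron-rich furan in a [4+2] cycloaddition and the hindered amine removes the only α-hydrogen of the endoperoxide (Kornblum–DeLaMare fragmentation), which fixes the carbonyl at C2 and the hydroxyl at C11a as in the presumed biogenesis of 12,8-olides from furanogermacranes.

Step 16
Reactants: 19 (4R,6Z,8R,10S)-8-acetoxy-3-[(tert-butyldiphenylsilyloxy)methyl]-10,11a-dihydroxy-6,10-dimethyl-2-oxo-2,4,5,8,9,10,11,11a-octahydrocyclodeca[b]furan-4-yl 2-methylprop-2-enoate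
Product: 21 (4R,6Z,8R,10S,11E)-8-acetoxy-3-[(tert-butyldiphenylsilyloxy)methyl]-10-hydroxy-6,10-dimethyl-2-oxo-2,4,5,8,9,10-hexahydrocyclodeca[b]furan-4-yl 2-methylprop-2-enoate, via pseudo-acid mesylate 20 (not isolated)
Conditions: MsCl, Et3N, CH2Cl2, −40 → 0 °C
Reagents that add atoms: none
Why: Sulfonylation of the hemiketal hydroxyl gives a pseudo-acid mesylate that ionises to the acyloxocarbenium ion and loses a C11 proton (dehydrative enol lactone formation, as in the dehydration of 8-hydroxy-12,8-olides), the fused ten-membered ring favouring the ring-cis 11E alkene.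

Step 17
Reactants: 21 (4R,6Z,8R,10S,11E)-8-acetoxy-3-[(tert-butyldiphenylsilyloxy)methyl]-10-hydroxy-6,10-dimethyl-2-oxo-2,4,5,8,9,10-hexahydrocyclodeca[b]furan-4-yl 2-methylprop-2-enoate
Product: 22 (4R,6Z,8R,10S,11E)-8-acetoxy-10-hydroxy-3-(hydroxymethyl)-6,10-dimethyl-2-oxo-2,4,5,8,9,10-hexahydrocyclodeca[b]furan-4-yl 2-methylprop-2-enoate
Conditions: HF·pyridine, pyridine, THF, 0 °C → rt
Reagents that add atoms: none
Why: Fluoride desilylation of the primary silyl ether under buffered non-basic conditions should spare the two esters, the enol lactone and the tertiary allylic alcohol.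

**Compound list**

1 | furan-3,4-diyldimethanol | OCc1cocc1CO | starting material
2 | {4-[(tert-butyldiphenylsilyloxy)methyl]furan-3-yl}methanol | OCc1cocc1CO[Si](c2ccccc2)(c3ccccc3)C(C)(C)C | intermediate
3 | lithium {4-[(tert-butyldiphenylsilyloxy)methyl]-2-lithiofuran-3-yl}methanolate (not isolated) | [Li]OCc1c([Li])occ1CO[Si](c2ccccc2)(c3ccccc3)C(C)(C)C | intermediate
4 | {2-allyl-4-[(tert-butyldiphenylsilyloxy)methyl]furan-3-yl}methanol | OCc1c(CC=C)occ1CO[Si](c2ccccc2)(c3ccccc3)C(C)(C)C | intermediate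
5 | 2-allyl-4-[(tert-butyldiphenylsilyloxy)methyl]furan-3-carbaldehyde | O=Cc1c(CC=C)occ1CO[Si](c2ccccc2)(c3ccccc3)C(C)(C)C | intermediate
6 | (1R)-1-{2-allyl-4-[(tert-butyldiphenylsilyloxy)methyl]furan-3-yl}but-3-yn-1-ol | C#CC[C@@H](O)c1c(CC=C)occ1CO[Si](c2ccccc2)(c3ccccc3)C(C)(C)C | intermediate
7 | (R)-2-allyl-4-[(tert-butyldiphenylsilyloxy)methyl]-3-[1-(triethylsilyloxy)but-3-yn-1-yl]furan | C#CC[C@@H](O[Si](CC)(CC)CC)c1c(CC=C)occ1CO[Si](c2ccccc2)(c3ccccc3)C(C)(C)C | intermediate
8 | (5R)-5-{2-allyl-4-[(tert-butyldiphenylsilyloxy)methyl]furan-3-yl}-N-methoxy-N-methyl-5-(triethylsilyloxy)pent-2-ynamide | CON(C)C(=O)C#CC[C@@H](O[Si](CC)(CC)CC)c1c(CC=C)occ1CO[Si](c2ccccc2)(c3ccccc3)C(C)(C)C | intermediate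
9 | (2Z,5R)-5-{2-allyl-4-[(tert-butyldiphenylsilyloxy)methyl]furan-3-yl}-N-methoxy-N,3-dimethyl-5-(triethylsilyloxy)pent-2-enamide | CON(C)C(=O)/C=C(C)\C[C@@H](O[Si](CC)(CC)CC)c1c(CC=C)occ1CO[Si](c2ccccc2)(c3ccccc3)C(C)(C)C | intermediate
10 | (3Z,6R)-6-{2-allyl-4-[(tert-butyldiphenylsilyloxy)methyl]furan-3-yl}-1-chloro-4-methyl-6-(triethylsilyloxy)hex-3-en-2-one | ClCC(=O)/C=C(C)\C[C@@H](O[Si](CC)(CC)CC)c1c(CC=C)occ1CO[Si](c2ccccc2)(c3ccccc3)C(C)(C)C | intermediate
11 | (3Z,6R)-6-{4-[(tert-butyldiphenylsilyloxy)methyl]-2-(2-oxopropyl)furan-3-yl}-1-chloro-4-methyl-6-(triethylsilyloxy)hex-3-en-2-one | ClCC(=O)/C=C(C)\C[C@@H](O[Si](CC)(CC)CC)c1c(CC(C)=O)occ1CO[Si](c2ccccc2)(c3ccccc3)C(C)(C)C | intermediate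
12 | diiodosamarium (3Z,6R)-hexa-1,3-dien-2-olate derived from 11 by loss of chloride (not isolated) | C=C(O[Sm](I)I)/C=C(C)\C[C@@H](O[Si](CC)(CC)CC)c1c(CC(C)=O)occ1CO[Si](c2ccccc2)(c3ccccc3)C(C)(C)C | intermediate
13 | (4R,6Z,10R)-3-[(tert-butyldiphenylsilyloxy)methyl]-10-hydroxy-6,10-dimethyl-4-(triethylsilyloxy)-4,5,10,11-tetrahydrocyclodeca[b]furan-8(9H)-one | CC[Si](CC)(CC)O[C@@H]1C/C(C)=C\C(=O)C[C@](C)(O)Cc2occ(CO[Si](c3ccccc3)(c4ccccc4)C(C)(C)C)c21 | intermediate
14 | (4R,6Z,8R,10S)-3-[(tert-butyldiphenylsilyloxy)methyl]-6,10-dimethyl-4-(triethylsilyloxy)-4,5,8,9,10,11-hexahydrocyclodeca[b]furan-8,10-diol | CC[Si](CC)(CC)O[C@@H]1C/C(C)=C\[C@H](O)C[C@](C)(O)Cc2occ(CO[Si](c3ccccc3)(c4ccccc4)C(C)(C)C)c21 | intermediate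
15 | (4R,6Z,8R,10S)-3-[(tert-butyldiphenylsilyloxy)methyl]-10-hydroxy-6,10-dimethyl-4-(triethylsilyloxy)-4,5,8,9,10,11-hexahydrocyclodeca[b]furan-8-yl acetate | CC[Si](CC)(CC)O[C@@H]1C/C(C)=C\[C@H](OC(C)=O)C[C@](C)(O)Cc2occ(CO[Si](c3ccccc3)(c4ccccc4)C(C)(C)C)c21 | intermediate
16 | (4R,6Z,8R,10S)-3-[(tert-butyldiphenylsilyloxy)methyl]-4,10-dihydroxy-6,10-dimethyl-4,5,8,9,10,11-hexahydrocyclodeca[b]furan-8-yl acetate | O[C@@H]1C/C(C)=C\[C@H](OC(C)=O)C[C@](C)(O)Cc2occ(CO[Si](c3ccccc3)(c4ccccc4)C(C)(C)C)c21 | intermediate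
17 | (4R,6Z,8R,10S)-8-acetoxy-3-[(tert-butyldiphenylsilyloxy)methyl]-10-hydroxy-6,10-dimethyl-4,5,8,9,10,11-hexahydrocyclodeca[b]furan-4-yl 2-methylprop-2-enoate | C=C(C)C(=O)O[C@@H]1C/C(C)=C\[C@H](OC(C)=O)C[C@](C)(O)Cc2occ(CO[Si](c3ccccc3)(c4ccccc4)C(C)(C)C)c21 | intermediate
18 | 2,11a-epidioxy adduct (furan endoperoxide) of 17, configuration at C2 and C11a open (not isolated) | C=C(C)C(=O)O[C@@H]1C/C(C)=C\[C@H](OC(C)=O)C[C@](C)(O)CC23OOC(O2)C(CO[Si](c4ccccc4)(c5ccccc5)C(C)(C)C)=C31 | intermediate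
19 | (4R,6Z,8R,10S)-8-acetoxy-3-[(tert-butyldiphenylsilyloxy)methyl]-10,11a-dihydroxy-6,10-dimethyl-2-oxo-2,4,5,8,9,10,11,11a-octahydrocyclodeca[b]furan-4-yl 2-methylprop-2-enoate, C11a configuration open | C=C(C)C(=O)O[C@@H]1C/C(C)=C\[C@H](OC(C)=O)C[C@](C)(O)CC2(O)OC(=O)C(CO[Si](c3ccccc3)(c4ccccc4)C(C)(C)C)=C21 | intermediate
20 | 11a-methanesulfonate of 19 (not isolated) | C=C(C)C(=O)O[C@@H]1C/C(C)=C\[C@H](OC(C)=O)C[C@](C)(O)CC2(OS(C)(=O)=O)OC(=O)C(CO[Si](c3ccccc3)(c4ccccc4)C(C)(C)C)=C21 | intermediate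
21 | (4R,6Z,8R,10S,11E)-8-acetoxy-3-[(tert-butyldiphenylsilyloxy)methyl]-10-hydroxy-6,10-dimethyl-2-oxo-2,4,5,8,9,10-hexahydrocyclodeca[b]furan-4-yl 2-methylprop-2-enoate | C=C(C)C(=O)O[C@@H]1C/C(C)=C\[C@H](OC(C)=O)C[C@](C)(O)/C=C2/OC(=O)C(CO[Si](c3ccccc3)(c4ccccc4)C(C)(C)C)=C21 | intermediate
22 | (4R,6Z,8R,10S,11E)-8-acetoxy-10-hydroxy-3-(hydroxymethyl)-6,10-dimethyl-2-oxo-2,4,5,8,9,10-hexahydrocyclodeca[b]furan-4-yl 2-methylprop-2-enoate | C=C(C)C(=O)O[C@@H]1C/C(C)=C\[C@H](OC(C)=O)C[C@](C)(O)/C=C2/OC(=O)C(CO)=C21 | target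

**Count and risks**

Total steps: 17. Longest linear sequence: 17 steps (from 1).

Steps most likely to fail:

1. Step 10 (ring closure). The samarium enolate may be protonated by the acidic C11 methylene of the furfuryl ketone, or react intermolecularly, before the ten-membered ring closes. The two faces of the C10 ketone may also be poorly differentiated in the chelated transition state. Fallback, a Mukaiyama aldol in place of a metal enolate: setting out from 11, reductive silylation of the α-chloro ketone (activated Zn, Me3SiCl, THF, 0 °C) would give the regiodefined silyl dienol ether (3Z,6R)-6-{4-[(tert-butyldiphenylsilyloxy)methyl]-2-(2-oxopropyl)furan-3-yl}-4-methyl-6-(triethylsilyloxy)-2-(trimethylsilyloxy)hexa-1,3-diene F1. This neutral nucleophile would be cyclized at high dilution with TiCl4 in CH2Cl2 at −78 °C onto the Lewis acid-activated ketone through an open transition state, which removes the basic enolate and offers a different facial bias. The fallback comes back to the route at ketol 13.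

2. Step 16 (dehydration to the ylidene butenolide). The free tertiary C10 alcohol may be sulfonylated or ionised, the β-hydroxy ketone form of the pseudo-acid may undergo retro-aldol ring opening under amine base, or elimination may be unselective. Fallback, with the tertiary alcohol masked first: setting out from 17, Et3SiOTf and 2,6-lutidine would give the 10-O-triethylsilyl ether of 17 F2. Photooxygenation as in step 15 would pass through the furan endoperoxide of F2 F3 to the 10-O-triethylsilyl ether of 19 F4. Trifluoroacetic anhydride and Et3N would then dehydrate it through the 11a-trifluoroacetate of F4 F5 to the 10-O-triethylsilyl ether of 21 F6. HF·pyridine would cleave both silyl ethers, and the fallback comes back to the route at target 22.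

3. Step 11 (C8 reduction). Hydride delivery may be governed by the conformation of the ten-membered ring and not by the boron chelate, giving poor or reversed facial selectivity at C8. Fallback, anti reduction followed by inversion: setting out from 13, Evans–Saksena reduction (Me4NBH(OAc)3, MeCN/AcOH, −30 °C; intramolecular hydride delivery from the C10 alkoxyborohydride) would give the 1,3-anti diol (4R,6Z,8S,10S)-3-[(tert-butyldiphenylsilyloxy)methyl]-6,10-dimethyl-4-(triethylsilyloxy)-4,5,8,9,10,11-hexahydrocyclodeca[b]furan-8,10-diol F7. A Mitsunobu reaction with acetic acid (PPh3, diisopropyl azodicarboxylate, THF, 0 °C) would invert C8 while installing the acetate, leaving the tertiary alcohol untouched. The fallback comes back to the route at acetate 15.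

Further compounds
F1 | step 10 | (3Z,6R)-6-{4-[(tert-butyldiphenylsilyloxy)methyl]-2-(2-oxopropyl)furan-3-yl}-4-methyl-6-(triethylsilyloxy)-2-(trimethylsilyloxy)hexa-1,3-diene | C=C(O[Si](C)(C)C)/C=C(C)\C[C@@H](O[Si](CC)(CC)CC)c1c(CC(C)=O)occ1CO[Si](c2ccccc2)(c3ccccc3)C(C)(C)C
F2 | step 16 | (4R,6Z,8R,10S)-8-acetoxy-3-[(tert-butyldiphenylsilyloxy)methyl]-6,10-dimethyl-10-(triethylsilyloxy)-4,5,8,9,10,11-hexahydrocyclodeca[b]furan-4-yl 2-methylprop-2-enoate | C=C(C)C(=O)O[C@@H]1C/C(C)=C\[C@H](OC(C)=O)C[C@](C)(O[Si](CC)(CC)CC)Cc2occ(CO[Si](c3ccccc3)(c4ccccc4)C(C)(C)C)c21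
F3 | step 16 | 2,11a-epidioxy adduct (furan endoperoxide) of F2, configuration at C2 and C11a open | C=C(C)C(=O)O[C@@H]1C/C(C)=C\[C@H](OC(C)=O)C[C@](C)(O[Si](CC)(CC)CC)CC23OOC(O2)C(CO[Si](c4ccccc4)(c5ccccc5)C(C)(C)C)=C31
F4 | step 16 | (4R,6Z,8R,10S)-8-acetoxy-3-[(tert-butyldiphenylsilyloxy)methyl]-11a-hydroxy-6,10-dimethyl-2-oxo-10-(triethylsilyloxy)-2,4,5,8,9,10,11,11a-octahydrocyclodeca[b]furan-4-yl 2-methylprop-2-enoate, C11a configuration open | C=C(C)C(=O)O[C@@H]1C/C(C)=C\[C@H](OC(C)=O)C[C@](C)(O[Si](CC)(CC)CC)CC2(O)OC(=O)C(CO[Si](c3ccccc3)(c4ccccc4)C(C)(C)C)=C21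
F5 | step 16 | 11a-trifluoroacetate of F4 | C=C(C)C(=O)O[C@@H]1C/C(C)=C\[C@H](OC(C)=O)C[C@](C)(O[Si](CC)(CC)CC)CC2(OC(=O)C(F)(F)F)OC(=O)C(CO[Si](c3ccccc3)(c4ccccc4)C(C)(C)C)=C21
F6 | step 16 | (4R,6Z,8R,10S,11E)-8-acetoxy-3-[(tert-butyldiphenylsilyloxy)methyl]-6,10-dimethyl-2-oxo-10-(triethylsilyloxy)-2,4,5,8,9,10-hexahydrocyclodeca[b]furan-4-yl 2-methylprop-2-enoate | C=C(C)C(=O)O[C@@H]1C/C(C)=C\[C@H](OC(C)=O)C[C@](C)(O[Si](CC)(CC)CC)/C=C2/OC(=O)C(CO[Si](c3ccccc3)(c4ccccc4)C(C)(C)C)=C21
F7 | step 11 | (4R,6Z,8S,10S)-3-[(tert-butyldiphenylsilyloxy)methyl]-6,10-dimethyl-4-(triethylsilyloxy)-4,5,8,9,10,11-hexahydrocyclodeca[b]furan-8,10-diol | CC[Si](CC)(CC)O[C@@H]1C/C(C)=C\[C@@H](O)C[C@](C)(O)Cc2occ(CO[Si](c3ccccc3)(c4ccccc4)C(C)(C)C)c21
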